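Ring B (C5–C10, eremophilane numbering) is disconnected at C5–C6 and C7–C8. The C8 carbinol next to the C7 isopropenyl group is an aldol motif (isopropenyl = methylenated acetyl), and quaternary C5 with its methyl is a tertiary radical born from an exocyclic methylene. One iron-hydride radical–polar crossover annulation therefore joins methyl vinyl ketone to a monocyclic methylidenecyclohexane aldehyde: hydrogen-atom transfer creates the C5 methyl and radical, Giese addition forms C5–C6, and the resulting enolate closes C7–C8 by aldol, setting C5, C7 and C8. The precursor already carries C3, C4, C9 and C10 from a CBS reduction and a proline aldol.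

Key step: step 10

Remark on numbering: the discussion uses eremophilane numbering (ring A = C1–C5 and C10; ring B = C5–C10; C14 = methyl on C5; C15 = methyl on C4; C11–C13 = side chain on C7). Names of bicyclic compounds use naphthalene numbering (C9 = 1, C8 = 2, C7 = 3, C6 = 4, C5 = 4a, C4 = 5, C3 = 6, C10 = 8a).

Step 1
Reactants: 1 2-methylcyclohex-2-en-1-one
Product: 2 (R)-2-methylcyclohex-2-en-1-ol
Conditions: (S)-2-methyl-CBS-oxazaborolidine (10 mol %), BH3·SMe2, THF, −20 °C; then MeOH
Reagents that add atoms: none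
Why: Corey–Bakshi–Shibata reduction, in which the substituted alkene carbon acts as the large ketone substituent, so the (S)-oxazaborolidine–borane complex should deliver hydride to the face that gives the R allylic alcohol (future C3).

Step 2
Reactants: 2 (R)-2-methylcyclohex-2-en-1-ol
Product: 3 tert-butyldimethyl{[(1R)-2-methylcyclohex-2-en-1-yl]oxy}silane
Conditions: TBSCl, imidazole, DMF, rt
Reagents that add atoms: tert-butyldimethylsilyl chloride, CC(C)(C)[Si](C)(C)Cl
Why: Imidazole-promoted silylation of a secondary allylic alcohol; no stereocenter is touched.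

Step 3
Reactants: 3 tert-butyldimethyl{[(1R)-2-methylcyclohex-2-en-1-yl]oxy}silane
Product: 5 (1R,2S,3R)-3-[(tert-butyldimethylsilyl)oxy]-2-methylcyclohexan-1-ol, via alkylborane 4 (not isolated)
Conditions: BH3·THF, THF, 0 °C to rt; then NaOH, H2O2, 0 °C
Reagents that add atoms: borane–tetrahydrofuran, B.C1CCOC1 (boron of 4 only); hydrogen peroxide, OO (hydroxyl oxygen of 5)
Why: Hydroboration–oxidation places boron on the less substituted alkene carbon, syn to hydrogen and anti to the allylic silyloxy group, and oxidation proceeds with retention; the two new stereocenters are not relied on, because one is oxidised and the other equilibrated in step 4.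

Step 4
Reactants: 5 (1R,2S,3R)-3-[(tert-butyldimethylsilyl)oxy]-2-methylcyclohexan-1-ol
Product: 7 (2S,3R)-3-[(tert-butyldimethylsilyl)oxy]-2-methylcyclohexan-1-one, via cis-ketone 6 (not isolated)
Conditions: (COCl)2, DMSO, CH2Cl2, −78 °C; Et3N, −78 °C to rt; then DBU (20 mol %), rt
Reagents that add atoms: none
Why: Swern oxidation gives the ketone without touching the silyl ether, and DBU-mediated enolisation should enrich the 2,3-trans diequatorial epimer 7; C2 (future C4) is equilibrated again in step 7, so the route does not depend on this equilibration being complete.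

Step 5
Reactants: 7 (2S,3R)-3-[(tert-butyldimethylsilyl)oxy]-2-methylcyclohexan-1-one; 8 dimethoxyacetaldehyde (60 wt % in water, excess)
Product: 9 (2S,3R,6R)-3-[(tert-butyldimethylsilyl)oxy]-6-[(1S)-1-hydroxy-2,2-dimethoxyethyl]-2-methylcyclohexan-1-one
Conditions: D-proline (30 mol %), DMSO, rt
Reagents that add atoms: none
Why: Proline-catalysed direct aldol reaction (enamine catalysis, List–Houk transition state) in which the enamine forms on the unsubstituted CH2 side with the C2 methyl axial, and the aldehyde is delivered anti to that methyl on the face set by the D-proline carboxylic acid (matched pair), which should give the anti aldol with 6R and 1'S (future C9) configuration.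

Step 6
Reactants: 9 (2S,3R,6R)-3-[(tert-butyldimethylsilyl)oxy]-6-[(1S)-1-hydroxy-2,2-dimethoxyethyl]-2-methylcyclohexan-1-one
Product: 10 (2S,3R,6R)-3-[(tert-butyldimethylsilyl)oxy]-6-[(1S)-1-[(tert-butyldimethylsilyl)oxy]-2,2-dimethoxyethyl]-2-methylcyclohexan-1-one
Conditions: TBSCl, imidazole, DMF, 35 °C
Reagents that add atoms: tert-butyldimethylsilyl chloride, CC(C)(C)[Si](C)(C)Cl
Why: Imidazole-promoted silylation of the aldol hydroxyl blocks retro-aldol cleavage in the following base step and leaves acetal and ketone untouched.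

Step 7
Reactants: 10 (2S,3R,6R)-3-[(tert-butyldimethylsilyl)oxy]-6-[(1S)-1-[(tert-butyldimethylsilyl)oxy]-2,2-dimethoxyethyl]-2-methylcyclohexan-1-one
Product: 11 (2S,3R,6S)-3-[(tert-butyldimethylsilyl)oxy]-6-[(1S)-1-[(tert-butyldimethylsilyl)oxy]-2,2-dimethoxyethyl]-2-methylcyclohexan-1-one
Conditions: DBU (0.3 equiv), toluene, rt
Reagents that add atoms: none
Why: Base-mediated epimerisation through the ketone enolate should move the axial C6 side chain of the kinetic aldol (and any residual C2 epimer) to the all-equatorial isomer, which sets C10 and C4 under thermodynamic control and turns the anti aldol into the required syn relation between C10 and C9.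

Step 8
Reactants: 11 (2S,3R,6S)-3-[(tert-butyldimethylsilyl)oxy]-6-[(1S)-1-[(tert-butyldimethylsilyl)oxy]-2,2-dimethoxyethyl]-2-methylcyclohexan-1-one
Product: 12 tert-butyl{[(1R,2R,4R)-4-[(1S)-1-[(tert-butyldimethylsilyl)oxy]-2,2-dimethoxyethyl]-2-methyl-3-methylidenecyclohexyl]oxy}dimethylsilane
Conditions: Cp2TiMe2, toluene, 70 °C, dark
Reagents that add atoms: dimethyltitanocene Cp2TiMe2, C[Ti](C)(C1C=CC=C1)C1C=CC=C1
Why: Petasis methylenation (titanocene methylidene, oxatitanacyclobutane) olefinates the hindered, enolisable ketone under non-basic conditions that spare the two β-silyloxy groups and the acetal; no stereocenter changes.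

Step 9
Reactants: 12 tert-butyl{[(1R,2R,4R)-4-[(1S)-1-[(tert-butyldimethylsilyl)oxy]-2,2-dimethoxyethyl]-2-methyl-3-methylidenecyclohexyl]oxy}dimethylsilane
Product: 14 (2S)-2-[(tert-butyldimethylsilyl)oxy]-2-[(1R,3R,4R)-4-[(tert-butyldimethylsilyl)oxy]-3-methyl-2-methylidenecyclohexyl]acetaldehyde, via collidinium salt 13 (not isolated)
Conditions: TESOTf, 2,4,6-collidine, CH2Cl2, 0 °C; then H2O, rt
Reagents that add atoms: water, O (aldehyde oxygen); 2,4,6-collidine, Cc1cc(C)nc(C)c1 (in 13 only); triethylsilyl triflate, CC[Si](CC)(CC)OS(=O)(=O)C(F)(F)F (counter-ion of 13 only)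
Why: Silyl triflate–collidine acetal cleavage converts the dimethyl acetal into a collidinium N,O-acetal salt that water hydrolyses to the aldehyde, under conditions too mild to touch the TBS ethers, the exocyclic alkene or the α-silyloxy stereocenter.

Step 10
Reactants: 14 (2S)-2-[(tert-butyldimethylsilyl)oxy]-2-[(1R,3R,4R)-4-[(tert-butyldimethylsilyl)oxy]-3-methyl-2-methylidenecyclohexyl]acetaldehyde; 15 methyl vinyl ketone (3 equiv)
Product: 17 (1S,2R,3R,4aR,5R,6R,8aR)-3-acetyl-1,6-bis[(tert-butyldimethylsilyl)oxy]-4a,5-dimethyldecahydronaphthalen-2-ol, via Giese-adduct enolate 16 (not isolated)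
Conditions: Fe(acac)3 (50 mol %), PhSiH3, ethylene glycol, ClCH2CH2Cl, 0 °C to rt
Reagents that add atoms: none
Why: The trivalent iron hydride formed from Fe(acac)3 and PhSiH3 transfers a hydrogen atom to the CH2 terminus of the electron-rich methylidene group of 14, which creates the C14 methyl and the tertiary C5 radical; this radical adds to the terminal carbon of methyl vinyl ketone (C5–C6), divalent iron reduces the resulting α-keto radical to enolate 16, and 16 adds to the C8 aldehyde (C7–C8) before it is protonated. The closest known reaction type is the hydrogen-atom-transfer-initiated Giese addition–aldol (radical–polar crossover) annulation of γ,δ-unsaturated aldehydes with enones. Ring B closes by a 6-(enolexo)-exo-trig aldol addition through a chair that is trans-fused to ring A. At C5 the radical should be attacked anti to both flanking equatorial substituents (C4 methyl and the C10 side chain), which places C6 equatorial and the new methyl axial; at C8 the chelated chair should put the aldehyde oxygen axial with the forming bond anti to the C9–O bond (Felkin–Anh); and at C7 the acetyl group takes the equatorial site, away from the axial C5 methyl, where it would also end by equilibration. The step needs hydrogen-atom transfer to the methylidene group and not to the enone or aldehyde, and ring closure faster than enolate protonation, which the nucleophilic 1,1-disubstituted alkene, the excess of enone and the six-membered aldehyde-terminated closure should secure.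

Step 11
Reactants: 17 (1S,2R,3R,4aR,5R,6R,8aR)-3-acetyl-1,6-bis[(tert-butyldimethylsilyl)oxy]-4a,5-dimethyldecahydronaphthalen-2-ol
Product: 18 (1S,2R,3S,4aR,5R,6R,8aR)-1,6-bis[(tert-butyldimethylsilyl)oxy]-4a,5-dimethyl-3-(prop-1-en-2-yl)decahydronaphthalen-2-ol
Conditions: Zn, CH2Br2, TiCl4, THF/CH2Cl2, 0 °C to rt
Reagents that add atoms: dibromomethane, BrCBr
Why: Lombardo methylenation (gem-dizinc methylene reagent activated by TiCl4) is non-basic, so the β-hydroxy ketone should be olefinated without retro-aldol cleavage or epimerisation at C7, and free hydroxyl groups and silyl ethers are tolerated.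

Step 12
Reactants: 18 (1S,2R,3S,4aR,5R,6R,8aR)-1,6-bis[(tert-butyldimethylsilyl)oxy]-4a,5-dimethyl-3-(prop-1-en-2-yl)decahydronaphthalen-2-ol
Product: 19 (1S,2R,3S,4aR,5R,6R,8aR)-4a,5-dimethyl-3-(prop-1-en-2-yl)decahydronaphthalene-1,2,6-triol
Conditions: TBAF, THF, rt to 50 °C
Reagents that add atoms: none
Why: Fluoride-mediated desilylation removes both secondary TBS ethers; no stereocenter is affected.

Step 13
Reactants: 19 (1S,2R,3S,4aR,5R,6R,8aR)-4a,5-dimethyl-3-(prop-1-en-2-yl)decahydronaphthalene-1,2,6-triol; 20 hex-2-ynoic acid (2.2 equiv)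
Product: 21 (1S,2R,3S,4aR,5R,6R,8aR)-2-hydroxy-4a,5-dimethyl-3-(prop-1-en-2-yl)decahydronaphthalene-1,6-diyl bis(hex-2-ynoate)
Conditions: DIC, DMAP (cat.), CH2Cl2, −20 to 0 °C
Reagents that add atoms: none
Why: Steglich esterification should acylate the two equatorial hydroxyls (C3 and C9) in preference to the axial C8 hydroxyl, which is flanked by the C7 isopropenyl group and C9 and is 1,3-diaxially compressed; the equatorial C9 ester is also the thermodynamic site should acyl migration occur.

Step 14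
Reactants: 21 (1S,2R,3S,4aR,5R,6R,8aR)-2-hydroxy-4a,5-dimethyl-3-(prop-1-en-2-yl)decahydronaphthalene-1,6-diyl bis(hex-2-ynoate)
Product: 22 (1S,2R,3S,4aR,5R,6R,8aR)-2-hydroxy-4a,5-dimethyl-3-(prop-1-en-2-yl)decahydronaphthalene-1,6-diyl bis[(2Z)-hex-2-enoate] (CNP0420276.1)
Conditions: H2 (1 atm), Pd/CaCO3 poisoned with Pb(OAc)2, quinoline, EtOAc, rt
Reagents that add atoms: none
Why: Lindlar semihydrogenation adds hydrogen syn to both conjugated alkynes to give the two Z enoates, and the poisoned catalyst should leave the 1,1-disubstituted alkene untouched.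

Compound list
1 | 2-methylcyclohex-2-en-1-one | CC1=CCCCC1=O | starting material
2 | (R)-2-methylcyclohex-2-en-1-ol | CC1=CCCC[C@H]1O | intermediate
3 | tert-butyldimethyl{[(1R)-2-methylcyclohex-2-en-1-yl]oxy}silane | CC1=CCCC[C@H]1O[Si](C)(C)C(C)(C)C | intermediate
4 | [(1R,2S,3R)-3-[(tert-butyldimethylsilyl)oxy]-2-methylcyclohexyl]borane (alkylborane) | B[C@H]1[C@H](C)[C@H](O[Si](C)(C)C(C)(C)C)CCC1 | intermediate
5 | (1R,2S,3R)-3-[(tert-butyldimethylsilyl)oxy]-2-methylcyclohexan-1-ol | O[C@H]1[C@H](C)[C@H](O[Si](C)(C)C(C)(C)C)CCC1 | intermediate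
6 | (2R,3R)-3-[(tert-butyldimethylsilyl)oxy]-2-methylcyclohexan-1-one (cis-ketone) | O=C1[C@H](C)[C@H](O[Si](C)(C)C(C)(C)C)CCC1 | intermediate
7 | (2S,3R)-3-[(tert-butyldimethylsilyl)oxy]-2-methylcyclohexan-1-one | O=C1[C@@H](C)[C@H](O[Si](C)(C)C(C)(C)C)CCC1 | intermediate
8 | dimethoxyacetaldehyde | COC(OC)C=O | starting material
9 | (2S,3R,6R)-3-[(tert-butyldimethylsilyl)oxy]-6-[(1S)-1-hydroxy-2,2-dimethoxyethyl]-2-methylcyclohexan-1-one | O=C1[C@@H](C)[C@H](O[Si](C)(C)C(C)(C)C)CC[C@@H]1[C@H](O)C(OC)OC | intermediate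
10 | (2S,3R,6R)-3-[(tert-butyldimethylsilyl)oxy]-6-[(1S)-1-[(tert-butyldimethylsilyl)oxy]-2,2-dimethoxyethyl]-2-methylcyclohexan-1-one | O=C1[C@@H](C)[C@H](O[Si](C)(C)C(C)(C)C)CC[C@@H]1[C@H](O[Si](C)(C)C(C)(C)C)C(OC)OC | intermediate
11 | (2S,3R,6S)-3-[(tert-butyldimethylsilyl)oxy]-6-[(1S)-1-[(tert-butyldimethylsilyl)oxy]-2,2-dimethoxyethyl]-2-methylcyclohexan-1-one | O=C1[C@@H](C)[C@H](O[Si](C)(C)C(C)(C)C)CC[C@H]1[C@H](O[Si](C)(C)C(C)(C)C)C(OC)OC | intermediate
12 | tert-butyl{[(1R,2R,4R)-4-[(1S)-1-[(tert-butyldimethylsilyl)oxy]-2,2-dimethoxyethyl]-2-methyl-3-methylidenecyclohexyl]oxy}dimethylsilane | C=C1[C@@H](C)[C@H](O[Si](C)(C)C(C)(C)C)CC[C@H]1[C@H](O[Si](C)(C)C(C)(C)C)C(OC)OC | intermediate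
13 | 1-[(2S)-2-[(tert-butyldimethylsilyl)oxy]-2-[(1R,3R,4R)-4-[(tert-butyldimethylsilyl)oxy]-3-methyl-2-methylidenecyclohexyl]-1-methoxyethyl]-2,4,6-trimethylpyridinium triflate (collidinium salt; mixture at the N,O-acetal carbon) | C=C1[C@@H](C)[C@H](O[Si](C)(C)C(C)(C)C)CC[C@H]1[C@H](O[Si](C)(C)C(C)(C)C)C(OC)[n+]2c(C)cc(C)cc2C.[O-]S(=O)(=O)C(F)(F)F | intermediate
14 | (2S)-2-[(tert-butyldimethylsilyl)oxy]-2-[(1R,3R,4R)-4-[(tert-butyldimethylsilyl)oxy]-3-methyl-2-methylidenecyclohexyl]acetaldehyde | C=C1[C@@H](C)[C@H](O[Si](C)(C)C(C)(C)C)CC[C@H]1[C@H](O[Si](C)(C)C(C)(C)C)C=O | intermediate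
15 | methyl vinyl ketone (but-3-en-2-one) | CC(=O)C=C | starting material
16 | iron-bound (Z)-enolate of 4-[(1R,2R,3R,6R)-3-[(tert-butyldimethylsilyl)oxy]-6-[(1S)-1-[(tert-butyldimethylsilyl)oxy]-2-oxoethyl]-1,2-dimethylcyclohexyl]butan-2-one (Giese-adduct enolate; drawn as the free enolate anion) | C/C([O-])=C/C[C@]1(C)[C@@H](C)[C@H](O[Si](C)(C)C(C)(C)C)CC[C@H]1[C@H](O[Si](C)(C)C(C)(C)C)C=O | intermediate
17 | (1S,2R,3R,4aR,5R,6R,8aR)-3-acetyl-1,6-bis[(tert-butyldimethylsilyl)oxy]-4a,5-dimethyldecahydronaphthalen-2-ol | CC(=O)[C@@H]1C[C@]2(C)[C@@H](C)[C@H](O[Si](C)(C)C(C)(C)C)CC[C@H]2[C@H](O[Si](C)(C)C(C)(C)C)[C@@H]1O | intermediate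
18 | (1S,2R,3S,4aR,5R,6R,8aR)-1,6-bis[(tert-butyldimethylsilyl)oxy]-4a,5-dimethyl-3-(prop-1-en-2-yl)decahydronaphthalen-2-ol | C=C(C)[C@@H]1C[C@]2(C)[C@@H](C)[C@H](O[Si](C)(C)C(C)(C)C)CC[C@H]2[C@H](O[Si](C)(C)C(C)(C)C)[C@@H]1O | intermediate
19 | (1S,2R,3S,4aR,5R,6R,8aR)-4a,5-dimethyl-3-(prop-1-en-2-yl)decahydronaphthalene-1,2,6-triol | C=C(C)[C@@H]1C[C@]2(C)[C@@H](C)[C@H](O)CC[C@H]2[C@H](O)[C@@H]1O | intermediate
20 | hex-2-ynoic acid | CCCC#CC(=O)O | starting material
21 | (1S,2R,3S,4aR,5R,6R,8aR)-2-hydroxy-4a,5-dimethyl-3-(prop-1-en-2-yl)decahydronaphthalene-1,6-diyl bis(hex-2-ynoate) | C=C(C)[C@@H]1C[C@]2(C)[C@@H](C)[C@H](OC(=O)C#CCCC)CC[C@H]2[C@H](OC(=O)C#CCCC)[C@@H]1O | intermediate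
22 | (1S,2R,3S,4aR,5R,6R,8aR)-2-hydroxy-4a,5-dimethyl-3-(prop-1-en-2-yl)decahydronaphthalene-1,6-diyl bis[(2Z)-hex-2-enoate] | C=C(C)[C@@H]1C[C@]2(C)[C@@H](C)[C@H](OC(=O)/C=C\CCC)CC[C@H]2[C@H](OC(=O)/C=C\CCC)[C@@H]1O | target

Total step count: 14. Longest linear sequence: 14 steps (1 to 22); compounds 8, 15 and 20 enter as purchased materials.

Steps most likely to fail

Step 10. The iron enolate may be protonated, or the aldehyde reduced, before ring closure; reversible hydrogen-atom transfer may move the methylidene double bond into the ring; and the radical may be attacked on the wrong face. The fallback sets out from acetal 12 and returns at 17, with the two bond formations separated. Reductive olefin coupling of 12 with methyl vinyl ketone (Fe(acac)3, PhSiH3, EtOH/ethylene glycol, 60 °C) should give the Giese ketone F1 with the aldehyde still masked. Silyl triflate–collidine cleavage of the acetal (TESOTf, 2,4,6-collidine, then H2O) should give the keto aldehyde F2. An amine-catalysed 6-(enolexo) intramolecular aldol addition (pyrrolidine, AcOH, CH2Cl2, 0 °C) should then close ring B to 17.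

Step 5. Enamine formation on the α-branched β-silyloxy ketone may be slow, silanol may be lost by β-elimination, and catalyst control over the aldehyde face may be incomplete. The fallback sets out from ketone 7 and returns at aldehyde 14, replacing enamine catalysis by a stoichiometric enolate and a chiral-pool aldehyde. The kinetic lithium enolate of 7 (LDA, THF, −78 °C) should add to (R)-2,3-O-isopropylideneglyceraldehyde under Zimmerman–Traxler (anti) and Felkin–Anh control to give the aldol F3. Silylation (TBSCl, imidazole, DMF) should give the silyl ether F4, and DBU equilibration the all-equatorial ketone F5. Petasis methylenation (Cp2TiMe2, toluene, 70 °C) should give the methylidene acetonide F6. Periodic acid (H5IO6, EtOAc, rt) should cleave the terminal acetonide and the liberated glycol in one pot to 14.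

Step 13. Acylation may spill over to the axial C8 hydroxyl, or the acyl group may migrate between O9 and O8. The fallback sets out from 18 and returns at 21, replacing intrinsic site selectivity by a protecting group. The free C8 hydroxyl of 18 should be etherified (4-methoxybenzyl trichloroacetimidate, La(OTf)3 cat., toluene) to the PMB ether F7. TBAF should give the diol F8, and esterification of both hydroxyls with hex-2-ynoic acid (DIC, DMAP) the bis-ynoate F9. DDQ (CH2Cl2, pH 7 buffer) should remove the PMB group to give 21.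

Further compounds
F1 | step 10 | 4-[(1R,2R,3R,6R)-3-[(tert-butyldimethylsilyl)oxy]-6-[(1S)-1-[(tert-butyldimethylsilyl)oxy]-2,2-dimethoxyethyl]-1,2-dimethylcyclohexyl]butan-2-one | CC(=O)CC[C@]1(C)[C@@H](C)[C@H](O[Si](C)(C)C(C)(C)C)CC[C@H]1[C@H](O[Si](C)(C)C(C)(C)C)C(OC)OC
F2 | step 10 | (2S)-2-[(tert-butyldimethylsilyl)oxy]-2-[(1R,2R,3R,4R)-4-[(tert-butyldimethylsilyl)oxy]-2,3-dimethyl-2-(3-oxobutyl)cyclohexyl]acetaldehyde | CC(=O)CC[C@]1(C)[C@@H](C)[C@H](O[Si](C)(C)C(C)(C)C)CC[C@H]1[C@H](O[Si](C)(C)C(C)(C)C)C=O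
F3 | step 5 | (2S,3R,6R)-3-[(tert-butyldimethylsilyl)oxy]-6-[(S)-[(4R)-2,2-dimethyl-1,3-dioxolan-4-yl](hydroxy)methyl]-2-methylcyclohexan-1-one | O=C1[C@@H](C)[C@H](O[Si](C)(C)C(C)(C)C)CC[C@@H]1[C@H](O)[C@H]2COC(C)(C)O2
F4 | step 5 | (2S,3R,6R)-3-[(tert-butyldimethylsilyl)oxy]-6-[(S)-[(tert-butyldimethylsilyl)oxy][(4R)-2,2-dimethyl-1,3-dioxolan-4-yl]methyl]-2-methylcyclohexan-1-one | O=C1[C@@H](C)[C@H](O[Si](C)(C)C(C)(C)C)CC[C@@H]1[C@H](O[Si](C)(C)C(C)(C)C)[C@H]2COC(C)(C)O2
F5 | step 5 | (2S,3R,6S)-3-[(tert-butyldimethylsilyl)oxy]-6-[(S)-[(tert-butyldimethylsilyl)oxy][(4R)-2,2-dimethyl-1,3-dioxolan-4-yl]methyl]-2-methylcyclohexan-1-one | O=C1[C@@H](C)[C@H](O[Si](C)(C)C(C)(C)C)CC[C@H]1[C@H](O[Si](C)(C)C(C)(C)C)[C@H]2COC(C)(C)O2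
F6 | step 5 | (4R)-4-[(S)-[(tert-butyldimethylsilyl)oxy][(1R,3R,4R)-4-[(tert-butyldimethylsilyl)oxy]-3-methyl-2-methylidenecyclohexyl]methyl]-2,2-dimethyl-1,3-dioxolane | C=C1[C@@H](C)[C@H](O[Si](C)(C)C(C)(C)C)CC[C@H]1[C@H](O[Si](C)(C)C(C)(C)C)[C@H]2COC(C)(C)O2
F7 | step 13 | (1S,2R,3S,4aR,5R,6R,8aR)-1,6-bis[(tert-butyldimethylsilyl)oxy]-2-[(4-methoxybenzyl)oxy]-4a,5-dimethyl-3-(prop-1-en-2-yl)decahydronaphthalene | C=C(C)[C@@H]1C[C@]2(C)[C@@H](C)[C@H](O[Si](C)(C)C(C)(C)C)CC[C@H]2[C@H](O[Si](C)(C)C(C)(C)C)[C@@H]1OCc3ccc(OC)cc3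
F8 | step 13 | (1S,2R,3S,4aR,5R,6R,8aR)-2-[(4-methoxybenzyl)oxy]-4a,5-dimethyl-3-(prop-1-en-2-yl)decahydronaphthalene-1,6-diol | C=C(C)[C@@H]1C[C@]2(C)[C@@H](C)[C@H](O)CC[C@H]2[C@H](O)[C@@H]1OCc3ccc(OC)cc3
F9 | step 13 | (1S,2R,3S,4aR,5R,6R,8aR)-2-[(4-methoxybenzyl)oxy]-4a,5-dimethyl-3-(prop-1-en-2-yl)decahydronaphthalene-1,6-diyl bis(hex-2-ynoate) | C=C(C)[C@@H]1C[C@]2(C)[C@@H](C)[C@H](OC(=O)C#CCCC)CC[C@H]2[C@H](OC(=O)C#CCCC)[C@@H]1OCc3ccc(OC)cc3
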